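**Retrosynthetic overview**
1. The butenolide ring is formed last, by C–O ring closure (5-exo-dig lactonisation) in a one-flask Pd/Cu coupling of a terminal (E)-enyne with (Z)-3-iodobut-2-enoic acid.
2. The C18 aldehyde comes from the 4α-methyl through the key C–N bond: 6α-hydroxyl-directed 1,5-hydrogen transfer and NO transfer (new cerium-photocatalysed transfer oximation), then transoximation.
3. The (13E)-alkene comes from zirconium-catalysed methylalumination of a terminal alkyne made from the C13 methyl ketone; the 8α-OH comes from Markovnikov hydration (C–O) of the 8(17)-alkene.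
4. Rings A and B, with C5, C6, C9 and C10, are taken intact from (+)-larixol; the butenolide is the only ring built.

Assumption: (+)-larixol from larch oleoresin counts as a cheap commercial chiral-pool material, and the target is drawn as the open 6α-hydroxy-18-aldehyde, which equilibrates with its 6α,18-lactol.
Numbering: labdane numbering throughout; C18 is the 4α (equatorial) methyl. From step 4 on, the alkene CH (former C16) is called C14 and the new methyl C16.

**Step 1**
Reactants: 1 (+)-larixol
Product: 2 hydroxy ketone 6α-hydroxy-14,15-dinorlabd-8(17)-en-13-one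
Conditions: KMnO4, acetone/H2O, 0 °C to rt
Reagents that add atoms: none
Why: Permanganate oxidative cleavage (dihydroxylation of the vinyl group, then glycol and α-ketol cleavage) degrades the tertiary vinyl carbinol to the methyl ketone while the hindered exocyclic alkene and the secondary 6α-OH survive, as in the classical manool degradation; no stereocenter is formed.

**Step 2**
Reactants: 2 hydroxy ketone
Product: 6 alkynol 14,15-dinorlabd-8(17)-en-13(16)-yn-6α-ol, via silyl ether 3 (not isolated), via enol phosphate 4 (not isolated), via silyl alkyne 5 (not isolated)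
Conditions: LiN(iPr)2 (1.05 equiv) then TMSCl, THF, −78 to 0 °C; LiN(iPr)2 (1.1 equiv) then ClP(O)(OEt)2, −78 °C; LiN(iPr)2 (2.5 equiv), −78 °C to rt; 1 M HCl work-up
Reagents that add atoms: none
Why: Negishi-type conversion of a methyl ketone into a terminal alkyne: the 6α-alkoxide is silylated in the flask, kinetic deprotonation at the methyl group gives the terminal enol phosphate, base-induced β-elimination gives the alkyne, and the silyl ether falls off on acidic work-up; no stereocenter is touched.

**Step 3**
Reactants: 6 alkynol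
Product: 7 alkyne diol 14,15-dinorlabd-13(16)-yne-6α,8α-diol
Conditions: Mn(dpm)3 (10 mol%), PhSiH3, O2 (1 atm), iPrOH/CH2Cl2, 0 °C
Reagents that add atoms: dioxygen O=O
Why: Mukaiyama hydration (metal-hydride hydrogen-atom transfer to the 1,1-disubstituted alkene, O2 capture of the tertiary C8 radical, silane reduction of the peroxide) is Markovnikov-selective and far faster on the alkene than on the alkyne; O2 should add on the α face because the β face is shielded by the 1,3-diaxial C10 methyl, which sets C8 as 8α-OH/8β-CH3 as in sclareol.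

**Step 4**
Reactants: 7 alkyne diol
Product: 9 vinyl iodide (13E)-14-iodo-15-norlabd-13-ene-6α,8α-diol, via alkenylalane 8 (not isolated)
Conditions: AlMe3 (5 equiv), Cp2ZrCl2 (0.5 equiv), CH2Cl2, 0 °C to rt; then I2, THF, −30 to 0 °C
Reagents that add atoms: trimethylaluminium C[Al](C)C; iodine [I][I]
Why: Negishi zirconium-catalysed methylalumination adds CH3 and Al syn across the terminal alkyne with Al at the terminus (both hydroxyls first become aluminium alkoxides), and iodinolysis with retention gives only the (E)-trisubstituted vinyl iodide, which fixes the C13=C14 geometry.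

**Step 5**
Reactants: 9 vinyl iodide
Product: 11 enyne diol (13E)-14-ethynyl-15-norlabd-13-ene-6α,8α-diol, via silyl enyne 10 (not isolated)
Conditions: HC≡CSiMe3, PdCl2(PPh3)2 (3 mol%), CuI (6 mol%), Et3N, THF, rt; then K2CO3, MeOH, rt
Reagents that add atoms: ethynyltrimethylsilane C#C[Si](C)(C)C
Why: Sonogashira coupling retains the alkene geometry, and K2CO3 in methanol then removes the alkynyl silane in the same flask to give the terminal (E)-enyne.

**Step 6**
Reactants: 11 enyne diol
Product: 13 oxime (13E)-14-ethynyl-6α,8α-dihydroxy-15-norlabd-13-en-18-al oxime, via nitroso compound 12 (not isolated)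
Conditions: CeCl3 (5 mol%), Bu4NCl (10 mol%), t-BuONO (1.5 equiv), NaHCO3, MeCN, 400 nm LEDs, 20 °C, Ar; then Et3N (cat.), 40 °C
Reagents that add atoms: tert-butyl nitrite CC(C)(C)ON=O
Why: Proposed new method: cerium-photocatalysed transfer oximation, a catalytic counterpart of the Barton reaction, in which the secondary 6α-hydroxyl exchanges onto tetravalent cerium (the hindered tertiary 8α-OH should bind far less), 400 nm ligand-to-metal charge transfer releases the 6α-alkoxy radical, 1,5-hydrogen transfer across the ring fusion takes H from the peri 4α-methyl (O to C18 about 2.5 Å, both equatorial) and not from the axial 4β-methyl, the C18 radical abstracts NO from tert-butyl nitrite to form the C18–N bond, the released tert-butoxy radical re-oxidises trivalent cerium, and base tautomerises the nitroso compound to the oxime; choosing one of the two C4 methyls sets the C4 stereocenter; closest known reactions: Barton nitrite ester photolysis and cerium-photocatalysed δ-C–H amination of free alcohols.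

**Step 7**
Reactants: 13 oxime
Product: 14 hydroxy aldehyde (13E)-14-ethynyl-6α,8α-dihydroxy-15-norlabd-13-en-18-al
Conditions: OHC–CO2H·H2O, NaOAc, THF/H2O, 40 °C
Reagents that add atoms: water O
Why: Transoximation passes hydroxylamine from the hindered aldoxime to glyoxylic acid, helped by the neighbouring 6α-OH through the cyclic lactol, and frees the non-enolisable aldehyde under buffered conditions that spare the tertiary alcohol and the enyne; no stereocenter changes.

**Step 8**
Reactants: 15 but-2-ynoic acid
Product: 16 (Z)-3-iodobut-2-enoic acid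
Conditions: NaI, AcOH, 115 °C
Reagents that add atoms: sodium iodide [Na+].[I-]
Why: Hydroiodination by conjugate addition of iodide and anti protonation gives the (Z)-β-iodo acid with iodine cis to the carboxyl group, the geometry needed for lactonisation.

**Step 9**
Reactants: 14 hydroxy aldehyde; 16 (Z)-3-iodobut-2-enoic acid
Product: 18 target CNP0278517.1, via enynoic acid 17 (not isolated)
Conditions: Pd(PPh3)4 (5 mol%), CuI (10 mol%), Et3N, MeCN, rt, dark
Reagents that add atoms: none
Why: Tandem Sonogashira coupling and 5-exo-dig lactonisation (Negishi-type γ-alkylidenebutenolide synthesis): the alkyne couples with retention, and the cis carboxylate then adds anti across the metal-activated alkyne, which closes the butenolide through its C–O bond and sets the exocyclic (Z)-alkene; the lactol or aldehyde and both hydroxyls should be inert.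

**Compound list**
1 | (+)-larixol, (13S)-labda-8(17),14-diene-6α,13-diol | C=C[C@@](C)(O)CC[C@@H]1[C@@]2(C)CCCC(C)(C)[C@@H]2[C@@H](O)CC1=C | starting material
2 | hydroxy ketone, 6α-hydroxy-14,15-dinorlabd-8(17)-en-13-one | CC(=O)CC[C@@H]1[C@@]2(C)CCCC(C)(C)[C@@H]2[C@@H](O)CC1=C | intermediate
3 | silyl ether, 6α-(trimethylsilyloxy)-14,15-dinorlabd-8(17)-en-13-one | CC(=O)CC[C@@H]1[C@@]2(C)CCCC(C)(C)[C@@H]2[C@@H](O[Si](C)(C)C)CC1=C | intermediate
4 | enol phosphate, diethyl 6α-(trimethylsilyloxy)-14,15-dinorlabda-8(17),13(16)-dien-13-yl phosphate | C=C(OP(=O)(OCC)OCC)CC[C@@H]1[C@@]2(C)CCCC(C)(C)[C@@H]2[C@@H](O[Si](C)(C)C)CC1=C | intermediate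
5 | silyl alkyne, 6α-(trimethylsilyloxy)-14,15-dinorlabd-8(17)-en-13(16)-yne | C#CCC[C@@H]1[C@@]2(C)CCCC(C)(C)[C@@H]2[C@@H](O[Si](C)(C)C)CC1=C | intermediate
6 | alkynol, 14,15-dinorlabd-8(17)-en-13(16)-yn-6α-ol | C#CCC[C@@H]1[C@@]2(C)CCCC(C)(C)[C@@H]2[C@@H](O)CC1=C | intermediate
7 | alkyne diol, 14,15-dinorlabd-13(16)-yne-6α,8α-diol | C#CCC[C@@H]1[C@@]2(C)CCCC(C)(C)[C@@H]2[C@@H](O)C[C@@]1(C)O | intermediate
8 | alkenylalane, (13E)-14-(dimethylalumanyl)-15-norlabd-13-ene-6α,8α-diol as its bis(dimethylaluminium) alkoxide | C[Al](C)/C=C(\C)CC[C@@H]1[C@@]2(C)CCCC(C)(C)[C@@H]2[C@@H](O[Al](C)C)C[C@@]1(C)O[Al](C)C | intermediate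
9 | vinyl iodide, (13E)-14-iodo-15-norlabd-13-ene-6α,8α-diol | I/C=C(\C)CC[C@@H]1[C@@]2(C)CCCC(C)(C)[C@@H]2[C@@H](O)C[C@@]1(C)O | intermediate
10 | silyl enyne, (13E)-14-[(trimethylsilyl)ethynyl]-15-norlabd-13-ene-6α,8α-diol | C[Si](C)(C)C#C/C=C(\C)CC[C@@H]1[C@@]2(C)CCCC(C)(C)[C@@H]2[C@@H](O)C[C@@]1(C)O | intermediate
11 | enyne diol, (13E)-14-ethynyl-15-norlabd-13-ene-6α,8α-diol | C#C/C=C(\C)CC[C@@H]1[C@@]2(C)CCCC(C)(C)[C@@H]2[C@@H](O)C[C@@]1(C)O | intermediate
12 | nitroso compound, (13E)-14-ethynyl-18-nitroso-15-norlabd-13-ene-6α,8α-diol | C#C/C=C(\C)CC[C@@H]1[C@@]2(C)CCC[C@@](C)(CN=O)[C@@H]2[C@@H](O)C[C@@]1(C)O | intermediate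
13 | oxime, (13E)-14-ethynyl-6α,8α-dihydroxy-15-norlabd-13-en-18-al (E)-oxime | C#C/C=C(\C)CC[C@@H]1[C@@]2(C)CCC[C@@](C)(/C=N/O)[C@@H]2[C@@H](O)C[C@@]1(C)O | intermediate
14 | hydroxy aldehyde, (13E)-14-ethynyl-6α,8α-dihydroxy-15-norlabd-13-en-18-al (with its 6α,18-lactol) | C#C/C=C(\C)CC[C@@H]1[C@@]2(C)CCC[C@@](C)(C=O)[C@@H]2[C@@H](O)C[C@@]1(C)O | intermediate
15 | but-2-ynoic acid | CC#CC(=O)O | starting material
16 | (Z)-3-iodobut-2-enoic acid | C/C(I)=C/C(=O)O | intermediate
17 | enynoic acid, (2Z,6E)-3,7-dimethylnona-2,6-dien-4-ynoic acid carrying the 6α,8α-dihydroxy-18-oxo decalin at C9 | OC(=O)/C=C(/C)C#C/C=C(\C)CC[C@@H]1[C@@]2(C)CCC[C@@](C)(C=O)[C@@H]2[C@@H](O)C[C@@]1(C)O | intermediate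
18 | target CNP0278517.1, (Z)-γ-ylidene-β-methylbutenolide with (13E)-alkene, 6α-OH, 8α-OH and 4α-CHO | CC1=CC(=O)O/C1=C\C=C(/C)CC[C@@H]1[C@@]2(C)CCC[C@@](C)(C=O)[C@@H]2[C@@H](O)C[C@@]1(C)O | target

**Totals**
Total step count: 9. Longest linear sequence: 8 (steps 1 to 7 and 9).

**Steps most likely to fail, with fallbacks**

Step 6 (the new method). The risks are alkoxy radical formation at the tertiary 8α-OH, background chlorine-radical chemistry, and slow NO transfer. The fallback is the classical stoichiometric Barton sequence, which is known chemistry. It sets out from 11: NOCl and pyridine (CH2Cl2, −30 °C) nitrosate only the secondary hydroxyl and give the isolated 6α-nitrite ester F1. Photolysis (365 nm, benzene, 10 °C) gives the nitroso compound 12, as its dimer, by NO rebound to the C18 radical. Warming in 2-propanol isomerises it to oxime 13, where the route is rejoined.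

Step 3. The risks are the diastereomer ratio at C8, hydrogen-atom transfer to the alkyne, and 5-exo cyclisation of the C8 radical onto the alkyne. The fallback is a two-step ionic hydration. It sets out from 6: mCPBA (NaHCO3, CH2Cl2, 0 °C) epoxidises the exocyclic alkene from the α face, the usual face for labd-8(17)-enes, to the 8α,17-epoxide F2. LiAlH4 (THF, 0 °C) then delivers hydride to C17 and gives 7, where the route is rejoined.

Step 9. The risks are 6-endo closure to the 2-pyranone and poor conversion with the unprotected lactol. The fallback separates C–C from C–O bond formation. It sets out from 14 and 16: 16 is esterified (MeI, K2CO3, DMF) to methyl (Z)-3-iodobut-2-enoate F3. This is coupled with 14 (PdCl2(PPh3)2, CuI, Et3N, THF) to the methyl (2Z,6E)-dienynoate F4. LiOH (THF/H2O) gives acid 17, now isolated, where the route is rejoined. AgNO3 (10 mol%, acetone, dark, rt) then closes 17 5-exo to 18.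

**Further compounds**
F1 | step 6 | 6α-nitrite ester of 11, (13E)-14-ethynyl-8α-hydroxy-15-norlabd-13-en-6α-yl nitrite | C#C/C=C(\C)CC[C@@H]1[C@@]2(C)CCCC(C)(C)[C@@H]2[C@@H](ON=O)C[C@@]1(C)O
F2 | step 3 | 8α,17-epoxide of 6, 8α,17-epoxy-14,15-dinorlabd-13(16)-yn-6α-ol | C#CCC[C@@H]1[C@@]2(C)CCCC(C)(C)[C@@H]2[C@@H](O)C[C@@]1(C3)O3
F3 | step 9 | methyl (Z)-3-iodobut-2-enoate | C/C(I)=C/C(=O)OC
F4 | step 9 | methyl ester of 17, methyl (2Z,6E)-dienynoate | COC(=O)/C=C(/C)C#C/C=C(\C)CC[C@@H]1[C@@]2(C)CCC[C@@](C)(C=O)[C@@H]2[C@@H](O)C[C@@]1(C)O
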